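## Retrosynthetic overview
1. Acredinone B (17) ⇒ isobenzofuranyl carbinol 15. In aqueous acid 15 isomerises (CHOH → CH2, isobenzofuran → 1,2-diacylbenzene), and the two MOM groups come off in the same pot.
2. 15 ⇒ key C–C bond: 1-lithioisobenzofuran 14 (masked acyl anion of the ring-B formyl carbon) plus keto-aldehyde 13 (ring-A half). Two formyl carbons are joined.
3. 14 and 13 ⇒ one batch of isobenzofuran 11, divided in two (metalation versus 1O2 oxidation) ⇒ methyl acetal 10. Both halves of the target are one building block.
4. 10 ⇒ lactol 9 ⇒ one-pot double directed lithiation of MOM ether 3 (from phenol 1), quenched first with 2,6-dimethoxybenzaldehyde 4 and then with DMF.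
5. Rings: all four benzene rings are bought. The only ring made is the five-membered O-ring (lactol and acetal in step 2, isobenzofuran in step 3), and steps 4 and 5 open it again.

Assumption: the target SMILES has no stereocentre and no defined stereoaxis, so acredinone B is treated as achiral. The stereocentres in 6–10, 12 and 15 form as racemic or diastereomeric mixtures and are all erased. Compounds 1 and 4 are catalogue chemicals.

## Route

Step 1
Reactants: 1 4-methoxy-3-methylphenol
Product: 3 1-methoxy-4-(methoxymethoxy)-2-methylbenzene, via sodium 4-methoxy-3-methylphenolate 2 (not isolated)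
Conditions: NaH (1.2 equiv), THF, 0 °C; MOMCl (1.2 equiv), 0 °C → rt
Reagents that add atoms: chloromethyl methyl ether (MOMCl), COCCl
Why: Williamson-type O-alkylation of the phenolate with a very reactive α-chloro ether gives a MOM acetal that survives organolithiums, is the strongest ortho-director on the ring for step 2 and falls off in the final acid treatment; no stereocentre is formed.

Step 2
Reactants: 3 1-methoxy-4-(methoxymethoxy)-2-methylbenzene; 4 2,6-dimethoxybenzaldehyde
Product: 10 3-(2,6-dimethoxyphenyl)-1,7-dimethoxy-4-(methoxymethoxy)-6-methyl-1,3-dihydroisobenzofuran (methyl acetal), via [5-methoxy-2-(methoxymethoxy)-4-methylphenyl]lithium 5 (not isolated), via lithium (2,6-dimethoxyphenyl)[5-methoxy-2-(methoxymethoxy)-4-methylphenyl]methanolate 6 (not isolated), via the C,O-dilithio species 7 (not isolated), via the dilithium DMF adduct 8 (not isolated), via the lactol 3-(2,6-dimethoxyphenyl)-7-methoxy-4-(methoxymethoxy)-6-methyl-1,3-dihydroisobenzofuran-1-ol 9 (not isolated)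
Conditions: n-BuLi (1.1 equiv), THF, 0 °C, 1 h; 4, −78 → 0 °C; n-BuLi (1.3 equiv), TMEDA, 0 °C → rt; DMF, −78 °C → rt; H2O work-up; crude, MeOH, PPTS (5 mol %), 3 Å MS, rt
Reagents that add atoms: N,N-dimethylformamide (DMF), CN(C)C=O; methanol, CO
Why: Two consecutive directed ortho-metalations run in one flask: OMOM out-competes OMe and sends the first lithium to its unhindered ortho C–H (para to CH3), 1,2-addition to 4 gives alkoxide 6, whose O–Li and the neighbouring OMe flank one and the same C–H so the second n-BuLi/TMEDA is delivered there (cooperative alkoxide/OMe-directed lithiation), DMF formylation, collapse of 8 and ring closure of the hydroxy aldehyde give lactol 9, and Fischer-type acetalisation of the crude lactol through a benzylic oxocarbenium ion (far faster than aryl MOM cleavage under PPTS) gives the stable, chromatographable acetal 10, whose two stereocentres arise unselectively (racemic cis/trans mixture) and are erased in step 3.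

Step 3
Reactants: 10 methyl acetal
Product: 11 1-(2,6-dimethoxyphenyl)-4-methoxy-7-(methoxymethoxy)-5-methylisobenzofuran
Conditions: MeLi (1.1 equiv), i-Pr2NH (10 mol %), THF, 0 °C; degassed H2O work-up, K2CO3-dried; kept as a THF stock solution, Ar, dark, −20 °C
Reagents that add atoms: none
Why: Base-induced 1,4-elimination of methanol from a 1-alkoxyphthalan (MeLi as stoichiometric base, catalytic LDA as proton shuttle; the doubly benzylic C3–H is removed and methoxide leaves from C1) gives the o-quinoid isobenzofuran 11, whose twisted bulky aryl group and two peri alkoxy groups slow dimerisation enough for it to be kept cold, dark and air-free in solution and divided between steps 4 and 5; both stereocentres of 10 vanish.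

Step 4
Reactants: 11 isobenzofuran (about 45 % of the stock solution)
Product: 13 2-(2,6-dimethoxybenzoyl)-6-methoxy-3-(methoxymethoxy)-5-methylbenzaldehyde, via the 1,3-endoperoxide of the isobenzofuran 12 (not isolated)
Conditions: O2, TPP (cat.), hν, CH2Cl2/THF, −78 °C; Me2S, −78 °C → rt
Reagents that add atoms: dioxygen, O=O
Why: The isobenzofuran diene undergoes a very fast [4+2] cycloaddition with singlet oxygen (the reaction that makes arylisobenzofurans standard 1O2 traps), and low-temperature Me2S reduction of the ozonide-like endoperoxide 12 unveils ketone and aldehyde without touching MOM, OMe or ArCH3; the stereocentres of 12 vanish.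

Step 5
Reactants: 11 isobenzofuran (1.15 equiv, rest of the stock solution); 13 keto-aldehyde (1.0 equiv)
Product: 17 acredinone B, via [3-(2,6-dimethoxyphenyl)-7-methoxy-4-(methoxymethoxy)-6-methylisobenzofuran-1-yl]lithium 14 (not isolated), via lithium isobenzofuranyl carbinolate 15 (not isolated), via di-O-MOM-acredinone B 16 (not isolated)
Conditions: 11, MeLi (1.1 equiv), i-Pr2NH (10 mol %), THF, 0 °C; 13, −78 → −20 °C; then degassed 3 M aq HCl, THF, Ar, rt → 45 °C
Reagents that add atoms: water, O
Why: Proposed new method: MeLi/cat. LDA (kept below the amount of 11 so that no free alkyllithium meets 13) removes the only furan-type α-H of 11 (acidified by the ring O, pre-coordinated by the peri OMe), so 14 is an acyl anion equivalent of the ring-B formyl carbon in which the otherwise interfering ortho aroyl C=O is tied up as the furan; 1,2-addition to the CHO of 13 (its tetra-ortho-substituted diaryl ketone is inert) joins two former aldehyde carbons, and the racemic carbinol centre of 15 is erased; in aqueous acid the furfuryl-type alcohol ionises, water adds at the aryl-bearing furan carbon, the hemiketal opens and the enol tautomerises, so 15-H isomerises to 16 (isobenzofuran → 1,2-diacylbenzene, CHOH → CH2), driven by recovery of benzenoid aromaticity and giving one constitution whichever half opens because both halves are identical, and the same acid then hydrolyses both MOM acetals; closest known reaction types are metalation and electrophile trapping of isobenzofurans, cross-benzoin addition of a masked acyl anion, and acid ring-opening of 2-furylcarbinols to 1,4-dicarbonyls (furfuryl alcohol → levulinate, first stage of the Piancatelli rearrangement).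

## Compound list
1 | 4-methoxy-3-methylphenol | Cc1cc(O)ccc1OC | starting material
2 | sodium 4-methoxy-3-methylphenolate | [Na+].[O-]c1ccc(OC)c(C)c1 | intermediate (not isolated)
3 | 1-methoxy-4-(methoxymethoxy)-2-methylbenzene | COCOc1ccc(OC)c(C)c1 | intermediate
4 | 2,6-dimethoxybenzaldehyde | COc1cccc(OC)c1C=O | starting material
5 | [5-methoxy-2-(methoxymethoxy)-4-methylphenyl]lithium | [Li]c1cc(OC)c(C)cc1OCOC | intermediate (not isolated)
6 | lithium (2,6-dimethoxyphenyl)[5-methoxy-2-(methoxymethoxy)-4-methylphenyl]methanolate (racemic) | [Li]OC(c1c(OC)cccc1OC)c1cc(OC)c(C)cc1OCOC | intermediate (not isolated)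
7 | C,O-dilithio species: 6 lithiated between CH(OLi)Ar and OMe (racemic) | [Li]OC(c1c(OC)cccc1OC)c1c([Li])c(OC)c(C)cc1OCOC | intermediate (not isolated)
8 | dilithium DMF adduct (α-dimethylamino alkoxide, diastereomer mixture) | [Li]OC(N(C)C)c1c(OC)c(C)cc(OCOC)c1C(O[Li])c1c(OC)cccc1OC | intermediate (not isolated)
9 | 3-(2,6-dimethoxyphenyl)-7-methoxy-4-(methoxymethoxy)-6-methyl-1,3-dihydroisobenzofuran-1-ol (racemic cis/trans mixture) | OC1OC(c2c(OC)cccc2OC)c2c(OCOC)cc(C)c(OC)c12 | intermediate (not isolated)
10 | 3-(2,6-dimethoxyphenyl)-1,7-dimethoxy-4-(methoxymethoxy)-6-methyl-1,3-dihydroisobenzofuran (racemic cis/trans mixture) | COC1OC(c2c(OC)cccc2OC)c2c(OCOC)cc(C)c(OC)c12 | intermediate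
11 | 1-(2,6-dimethoxyphenyl)-4-methoxy-7-(methoxymethoxy)-5-methylisobenzofuran (kept in solution) | COCOc1cc(C)c(OC)c2coc(-c3c(OC)cccc3OC)c12 | intermediate
12 | 1,3-epidioxy adduct (endoperoxide) of 11 (racemic) | COCOc1cc(C)c(OC)c2C3OOC(O3)(c4c(OC)cccc4OC)c12 | intermediate (not isolated)
13 | 2-(2,6-dimethoxybenzoyl)-6-methoxy-3-(methoxymethoxy)-5-methylbenzaldehyde | O=Cc1c(OC)c(C)cc(OCOC)c1C(=O)c1c(OC)cccc1OC | intermediate
14 | [3-(2,6-dimethoxyphenyl)-7-methoxy-4-(methoxymethoxy)-6-methylisobenzofuran-1-yl]lithium | [Li]c1oc(-c2c(OC)cccc2OC)c2c(OCOC)cc(C)c(OC)c12 | intermediate (not isolated)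
15 | lithium [2-(2,6-dimethoxybenzoyl)-6-methoxy-3-(methoxymethoxy)-5-methylphenyl][3-(2,6-dimethoxyphenyl)-7-methoxy-4-(methoxymethoxy)-6-methylisobenzofuran-1-yl]methanolate (racemic) | [Li]OC(c1oc(-c2c(OC)cccc2OC)c2c(OCOC)cc(C)c(OC)c12)c1c(OC)c(C)cc(OCOC)c1C(=O)c1c(OC)cccc1OC | intermediate (not isolated)
16 | 1,2-bis[2-(2,6-dimethoxybenzoyl)-6-methoxy-3-(methoxymethoxy)-5-methylphenyl]ethan-1-one (di-O-MOM-acredinone B) | COCOc1cc(C)c(OC)c(CC(=O)c2c(OC)c(C)cc(OCOC)c2C(=O)c2c(OC)cccc2OC)c1C(=O)c1c(OC)cccc1OC | intermediate (not isolated)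
17 | acredinone B, 1,2-bis[2-(2,6-dimethoxybenzoyl)-3-hydroxy-6-methoxy-5-methylphenyl]ethan-1-one (achiral) | COc1cccc(OC)c1C(=O)c1c(O)cc(C)c(OC)c1CC(=O)c1c(OC)c(C)cc(O)c1C(=O)c1c(OC)cccc1OC | target

## Step count and risks
Total step count: 5. Longest linear sequence: 5 (1 → 3 → 10 → 11 → 13 → 17; isobenzofuran 11 is used in both step 4 and step 5).

**Step 5 (highest risk).** Metalation of 11 may be incomplete. The very hindered addition may be slow. The acid cascade may leak into a benzopyrylium salt or an indenone. The fallback sets out from 13 and comes back at 16. One portion of 13 is condensed with TsNHNH2 (MeOH, rt) to the (E)-N-tosylhydrazone of 13 F1. Heating F1 with a second equivalent of 13 and Cs2CO3 in dioxane (110 °C) causes Bamford–Stevens loss of sulfinate. This gives the 2-aroylaryldiazomethane F2. Its nucleophilic carbon adds to the CHO of 13, and a 1,2-hydride shift with loss of N2 gives 16 directly. Compound 16 is then taken to 17 with aq HCl/THF, as in the last stage of step 5.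

**Step 2.** The second lithiation may go to the C–H between OMOM and CH3 or onto the dimethoxyphenyl ring. The fallback sets out from 3 and comes back at 11. Compound 3 is lithiated as in the first stage of step 2 and quenched with ClC(O)NEt2 to give N,N-diethyl-5-methoxy-2-(methoxymethoxy)-4-methylbenzamide F3. The tertiary amide and the OMe flank the same C–H, so s-BuLi/TMEDA (−78 °C) then DMF gives the 2-formyl amide F4. NaBH4 gives the 2-(hydroxymethyl) amide F5. Warming F5 with PPTS in toluene at 80 °C lactonises it to 4-methoxy-7-(methoxymethoxy)-5-methylphthalide F6; 1.1 equiv of PPTS is used because it takes up the liberated amine. One equivalent of 2,6-dimethoxyphenyllithium F7 (from 1,3-dimethoxybenzene and n-BuLi) adds to the lactone to give the cyclic hemiketal F8. MeOH/PPTS converts F8 into the methyl ketal F9. F9 takes the place of 10 in step 3: MeLi/cat. i-Pr2NH removes an unhindered OCH2 proton, expels methoxide and gives 11.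

**Step 3.** The hindered benzhydrylic C–H may resist elimination, or 11 may dimerise or oxidise while it is stored. The fallback sets out from 9 and comes back at 13. Step 2 is stopped after the aqueous work-up, and NaBH4 (MeOH, 0 °C) reduces the crude lactol 9 to the benzhydrol/benzyl alcohol diol F10. A double Swern oxidation follows, with excess (COCl)2/DMSO and then Et3N at −78 °C. Both alcohols are activated before base is added, so no lactol or phthalide forms, and 13 is obtained without any isobenzofuran. If 11 cannot be had at all, this 13 is carried on through the fallback given for step 5, which needs only 13.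

## Further compounds
F1 | step 5 | N'-{(E)-[2-(2,6-dimethoxybenzoyl)-6-methoxy-3-(methoxymethoxy)-5-methylphenyl]methylidene}-4-methylbenzenesulfonohydrazide | Cc1ccc(cc1)S(=O)(=O)N/N=C/c1c(OC)c(C)cc(OCOC)c1C(=O)c1c(OC)cccc1OC
F2 | step 5 | [2-(diazomethyl)-3-methoxy-6-(methoxymethoxy)-4-methylphenyl](2,6-dimethoxyphenyl)methanone | [N-]=[N+]=Cc1c(OC)c(C)cc(OCOC)c1C(=O)c1c(OC)cccc1OC
F3 | step 2 | N,N-diethyl-5-methoxy-2-(methoxymethoxy)-4-methylbenzamide | CCN(CC)C(=O)c1cc(OC)c(C)cc1OCOC
F4 | step 2 | N,N-diethyl-2-formyl-3-methoxy-6-(methoxymethoxy)-4-methylbenzamide | CCN(CC)C(=O)c1c(C=O)c(OC)c(C)cc1OCOC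
F5 | step 2 | N,N-diethyl-2-(hydroxymethyl)-3-methoxy-6-(methoxymethoxy)-4-methylbenzamide | CCN(CC)C(=O)c1c(CO)c(OC)c(C)cc1OCOC
F6 | step 2 | 4-methoxy-7-(methoxymethoxy)-5-methylisobenzofuran-1(3H)-one | O=C1OCc2c(OC)c(C)cc(OCOC)c12
F7 | step 2 | 2,6-dimethoxyphenyllithium | [Li]c1c(OC)cccc1OC
F8 | step 2 | 1-(2,6-dimethoxyphenyl)-4-methoxy-7-(methoxymethoxy)-5-methyl-1,3-dihydroisobenzofuran-1-ol (racemic) | OC1(c2c(OC)cccc2OC)OCc2c(OC)c(C)cc(OCOC)c12
F9 | step 2 | 1-(2,6-dimethoxyphenyl)-1,4-dimethoxy-7-(methoxymethoxy)-5-methyl-1,3-dihydroisobenzofuran (racemic) | COC1(c2c(OC)cccc2OC)OCc2c(OC)c(C)cc(OCOC)c12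
F10 | step 3 | (2,6-dimethoxyphenyl)[2-(hydroxymethyl)-3-methoxy-6-(methoxymethoxy)-4-methylphenyl]methanol (racemic) | OCc1c(OC)c(C)cc(OCOC)c1C(O)c1c(OC)cccc1OC
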